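**Retrosynthetic overview**
1. Final bond: N-acylation of the free aminotriol (sphingoid base) with (2R)-2-hydroxypentacosanoic acid, the acid coming from methyl (R)-glycidate and a C22 Grignard reagent.
2. C6=C7 (E): Julia–Kocienski olefination of a C1–C6 phenyltetrazolyl (PT) sulfone with a C7–C17 cyclopropyl aldehyde.
3. Sulfone: L-serine → Garner's aldehyde → Z-Wittig → substrate-controlled syn-dihydroxylation (sets C3 and C4).
4. Aldehyde: the trans-cyclopropane is closed by a Michael-initiated ring closure (Cu-catalysed asymmetric conjugate addition of BuMgBr to methyl 4-chlorocrotonate, then intramolecular enolate alkylation), followed by Wittig/diimide chain extension.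
5. Ring order: the cyclopropane, the only ring of the target, is closed in step 1; the oxazolidine (step 8) and dioxolane (step 12) are protecting rings removed in step 19.

The absolute configuration of (1S,2S)-4 is set in step 1, with the face of addition chosen by the enantiomer of Tol-BINAP used.

**Tail fragment (C7–C17)**

Step 1
Reactants: 1 methyl (2E)-4-chlorobut-2-enoate; 2 n-butylmagnesium bromide
Product: 4 methyl (1S,2S)-2-butylcyclopropane-1-carboxylate, via bromomagnesium enolate 3 (not isolated)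
Conditions: CuI (2 mol%), Tol-BINAP (3 mol%, whichever enantiomer leads to (1S,2S)-4), CH2Cl2, –78 °C, slow addition of 2 (1.2 equiv, Et2O), then –78 °C → rt
Reagents that add atoms: none
Why: Cu/Tol-BINAP-catalysed asymmetric Michael addition of the Grignard reagent sets the butyl-bearing centre as the (3R) enolate 3, which on warming closes the ring by intramolecular 3-exo-tet alkylation at CH2Cl (Michael-initiated ring closure), trans because ester and butyl avoid each other in the closing transition state.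

Step 2
Reactants: 4 methyl (1S,2S)-2-butylcyclopropane-1-carboxylate
Product: 5 [(1S,2S)-2-butylcyclopropyl]methanol
Conditions: LiAlH4, Et2O, 0 °C → rt; Fieser work-up
Reagents that add atoms: none
Why: Hydride reduction of the ester to the primary alcohol touches neither ring stereocentre.

Step 3
Reactants: 5 [(1S,2S)-2-butylcyclopropyl]methanol
Product: 6 (1S,2S)-2-butylcyclopropane-1-carbaldehyde
Conditions: Dess–Martin periodinane, CH2Cl2, 0 °C → rt; used crude (volatile)
Reagents that add atoms: none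
Why: Dess–Martin oxidation stops at the aldehyde, and the cyclopropyl α-CH does not enolise, so the trans configuration is kept.

Step 4
Reactants: 7 2-(3-chloropropyl)-1,3-dioxolane
Product: 8 [3-(1,3-dioxolan-2-yl)propyl]triphenylphosphonium iodide
Conditions: PPh3, NaI, MeCN, reflux
Reagents that add atoms: triphenylphosphine, c1ccccc1P(c1ccccc1)c1ccccc1; sodium iodide, [Na+].[I-]
Why: Finkelstein exchange followed by SN2 quaternisation of PPh3 at the primary carbon under neutral conditions leaves the acetal intact.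

Step 5
Reactants: 6 (1S,2S)-2-butylcyclopropane-1-carbaldehyde; 8 [3-(1,3-dioxolan-2-yl)propyl]triphenylphosphonium iodide
Product: 10 2-[(3Z)-4-[(1S,2S)-2-butylcyclopropyl]but-3-en-1-yl]-1,3-dioxolane, via phosphonium ylide 9 (not isolated)
Conditions: NaHMDS, THF, –78 → 0 °C; then 6, –78 °C → rt
Reagents that add atoms: none
Why: Wittig olefination with a non-stabilised ylide forms the C10–C11 bond (mainly Z, irrelevant because the alkene is reduced next).

Step 6
Reactants: 10 2-[(3Z)-4-[(1S,2S)-2-butylcyclopropyl]but-3-en-1-yl]-1,3-dioxolane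
Product: 11 2-{4-[(1S,2S)-2-butylcyclopropyl]butyl}-1,3-dioxolane
Conditions: TsNHNH2, NaOAc, DME/H2O, reflux
Reagents that add atoms: none
Why: Diimide reduction transfers H2 in a concerted syn fashion and saturates the alkene without the hydrogenolysis of the adjacent cyclopropane that Pd/H2 would risk.

Step 7
Reactants: 11 2-{4-[(1S,2S)-2-butylcyclopropyl]butyl}-1,3-dioxolane
Product: 12 5-[(1S,2S)-2-butylcyclopropyl]pentanal
Conditions: 1 M HCl, THF, rt
Reagents that add atoms: water, O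
Why: Acid-catalysed acetal hydrolysis releases the aldehyde, and dilute acid at room temperature does not open a dialkylcyclopropane.

**Head fragment (C1–C6)**

Step 8
Reactants: 13 methyl N-(tert-butoxycarbonyl)-L-serinate
Product: 14 3-tert-butyl 4-methyl (4S)-2,2-dimethyl-1,3-oxazolidine-3,4-dicarboxylate
Conditions: 2,2-dimethoxypropane, BF3·OEt2 (cat.), acetone, rt
Reagents that add atoms: 2,2-dimethoxypropane, COC(C)(C)OC
Why: N,O-acetalisation (transketalisation) masks NH and OH in one ring, and the serine stereocentre, the later C2, is not involved.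

Step 9
Reactants: 14 3-tert-butyl 4-methyl (4S)-2,2-dimethyl-1,3-oxazolidine-3,4-dicarboxylate
Product: 15 tert-butyl (4S)-4-formyl-2,2-dimethyl-1,3-oxazolidine-3-carboxylate
Conditions: DIBAL-H, toluene, –78 °C; MeOH, then Rochelle salt
Reagents that add atoms: none
Why: Partial DIBAL reduction halts at the tetrahedral aluminium hemiacetal at –78 °C and gives Garner's aldehyde without epimerisation.

Step 10
Reactants: 15 tert-butyl (4S)-4-formyl-2,2-dimethyl-1,3-oxazolidine-3-carboxylate; 16 [3-(benzyloxy)propyl]triphenylphosphonium bromide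
Product: 18 tert-butyl (4R)-4-[(1Z)-4-(benzyloxy)but-1-en-1-yl]-2,2-dimethyl-1,3-oxazolidine-3-carboxylate, via phosphonium ylide 17 (not isolated)
Conditions: KHMDS, THF, –78 → 0 °C; then 15, –78 °C → rt
Reagents that add atoms: none
Why: Salt-free Wittig reaction of a non-stabilised ylide gives the Z-alkene needed for an erythro diol, and the low temperature protects the α-amino aldehyde from epimerisation (the descriptor changes to R by CIP priority only).

Step 11
Reactants: 18 tert-butyl (4R)-4-[(1Z)-4-(benzyloxy)but-1-en-1-yl]-2,2-dimethyl-1,3-oxazolidine-3-carboxylate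
Product: 19 tert-butyl (4S)-4-[(1S,2R)-4-(benzyloxy)-1,2-dihydroxybutyl]-2,2-dimethyl-1,3-oxazolidine-3-carboxylate
Conditions: OsO4 (2.5 mol%), NMO (1.5 equiv), acetone/H2O (8:1), rt; minor diastereomer removed by chromatography
Reagents that add atoms: 4-methylmorpholine N-oxide, C[N+]1([O-])CCOCC1; water, O; osmium tetroxide (catalytic O carrier), O=[Os](=O)(=O)=O
Why: Upjohn syn-dihydroxylation of the Z-alkene fixes the 3,4-erythro relationship, and OsO4 attacks anti to the allylic nitrogen in the A(1,3)-minimised conformer (Kishi's empirical rule), giving the (3S,4R) D-ribo array.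

Step 12
Reactants: 19 tert-butyl (4S)-4-[(1S,2R)-4-(benzyloxy)-1,2-dihydroxybutyl]-2,2-dimethyl-1,3-oxazolidine-3-carboxylate
Product: 20 tert-butyl (4S)-4-[(4S,5R)-5-[2-(benzyloxy)ethyl]-2,2-dimethyl-1,3-dioxolan-4-yl]-2,2-dimethyl-1,3-oxazolidine-3-carboxylate
Conditions: 2,2-dimethoxypropane, PPTS (cat.), CH2Cl2, rt
Reagents that add atoms: 2,2-dimethoxypropane, COC(C)(C)OC
Why: Acid-catalysed transketalisation closes the cis-dioxolane on the 1,2-diol under conditions mild enough for the Boc group and the N,O-acetonide.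

Step 13
Reactants: 20 tert-butyl (4S)-4-[(4S,5R)-5-[2-(benzyloxy)ethyl]-2,2-dimethyl-1,3-dioxolan-4-yl]-2,2-dimethyl-1,3-oxazolidine-3-carboxylate
Product: 21 tert-butyl (4S)-4-[(4S,5R)-5-(2-hydroxyethyl)-2,2-dimethyl-1,3-dioxolan-4-yl]-2,2-dimethyl-1,3-oxazolidine-3-carboxylate
Conditions: H2 (1 atm), 10% Pd/C, EtOAc, rt
Reagents that add atoms: none
Why: Hydrogenolysis removes the benzyl ether at a stage where no alkene or cyclopropane is present.

Step 14
Reactants: 21 tert-butyl (4S)-4-[(4S,5R)-5-(2-hydroxyethyl)-2,2-dimethyl-1,3-dioxolan-4-yl]-2,2-dimethyl-1,3-oxazolidine-3-carboxylate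
Product: 22 tert-butyl (4S)-4-[(4S,5R)-2,2-dimethyl-5-{2-[(1-phenyl-1H-tetrazol-5-yl)sulfanyl]ethyl}-1,3-dioxolan-4-yl]-2,2-dimethyl-1,3-oxazolidine-3-carboxylate
Conditions: 1-phenyl-1H-tetrazole-5-thiol, PPh3, DIAD, THF, 0 °C → rt
Reagents that add atoms: 1-phenyl-1H-tetrazole-5-thiol, Sc1nnnn1-c1ccccc1
Why: Mitsunobu reaction turns the primary alcohol into the thioether by SN2 displacement of the oxyphosphonium by the acidic thiol.

Step 15
Reactants: 22 tert-butyl (4S)-4-[(4S,5R)-2,2-dimethyl-5-{2-[(1-phenyl-1H-tetrazol-5-yl)sulfanyl]ethyl}-1,3-dioxolan-4-yl]-2,2-dimethyl-1,3-oxazolidine-3-carboxylate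
Product: 23 tert-butyl (4S)-4-[(4S,5R)-2,2-dimethyl-5-{2-[(1-phenyl-1H-tetrazol-5-yl)sulfonyl]ethyl}-1,3-dioxolan-4-yl]-2,2-dimethyl-1,3-oxazolidine-3-carboxylate
Conditions: 30% H2O2, (NH4)6Mo7O24·4H2O (10 mol%), EtOH, 0 °C → rt
Reagents that add atoms: hydrogen peroxide, OO
Why: Molybdate-catalysed peroxide oxidation takes the sulfide to the sulfone, and the near-neutral medium spares the Boc group and both acetonides.

**Acid fragment**

Step 16
Reactants: 24 1-bromodocosane; 25 methyl (2R)-oxirane-2-carboxylate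
Product: 27 methyl (2R)-2-hydroxypentacosanoate, via docosylmagnesium bromide 26 (not isolated)
Conditions: Mg, THF, 50 °C; then CuI (10 mol%), 25, THF, –30 → –10 °C; aq. NH4Cl
Reagents that add atoms: none
Why: Copper-catalysed Grignard opening of the glycidic ester at the unhindered CH2 terminus leaves the C2–O bond untouched, so the (R) centre of the chiral-pool epoxide becomes the (2R) carbinol.

Step 17
Reactants: 27 methyl (2R)-2-hydroxypentacosanoate
Product: 28 (2R)-2-hydroxypentacosanoic acid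
Conditions: LiOH·H2O, THF/MeOH/H2O, 50 °C; then 1 M HCl
Reagents that add atoms: lithium hydroxide (its O becomes the acid OH), [Li+].[OH-]
Why: Saponification (BAc2) of the methyl ester under mild base does not racemise the α-hydroxy centre.

**Assembly**

Step 18
Reactants: 23 tert-butyl (4S)-4-[(4S,5R)-2,2-dimethyl-5-{2-[(1-phenyl-1H-tetrazol-5-yl)sulfonyl]ethyl}-1,3-dioxolan-4-yl]-2,2-dimethyl-1,3-oxazolidine-3-carboxylate; 12 5-[(1S,2S)-2-butylcyclopropyl]pentanal
Product: 30 tert-butyl (4S)-4-[(4S,5R)-5-[(2E)-7-[(1S,2S)-2-butylcyclopropyl]hept-2-en-1-yl]-2,2-dimethyl-1,3-dioxolan-4-yl]-2,2-dimethyl-1,3-oxazolidine-3-carboxylate, via potassium sulfonyl carbanion 29 (not isolated)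
Conditions: KHMDS, DME, –60 °C; then 12, –60 °C → rt
Reagents that add atoms: none
Why: Julia–Kocienski olefination, in which the metallated PT-sulfone adds to the aldehyde and Smiles rearrangement with loss of SO2 and tetrazolate gives the (E)-C6=C7 alkene, E being favoured by KHMDS in DME.

Step 19
Reactants: 30 tert-butyl (4S)-4-[(4S,5R)-5-[(2E)-7-[(1S,2S)-2-butylcyclopropyl]hept-2-en-1-yl]-2,2-dimethyl-1,3-dioxolan-4-yl]-2,2-dimethyl-1,3-oxazolidine-3-carboxylate
Product: 31 (2S,3S,4R,6E)-2-amino-11-[(1S,2S)-2-butylcyclopropyl]undec-6-ene-1,3,4-triol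
Conditions: TFA/H2O (9:1), 0 °C → rt, 1 h; evaporate; aq. NaHCO3 work-up
Reagents that add atoms: none
Why: Acidolysis removes the Boc group and hydrolyses both isopropylidene acetals in one operation without breaking a bond at any stereocentre, and the short cold exposure leaves the alkene and the dialkylcyclopropane intact.

Step 20
Reactants: 31 (2S,3S,4R,6E)-2-amino-11-[(1S,2S)-2-butylcyclopropyl]undec-6-ene-1,3,4-triol; 28 (2R)-2-hydroxypentacosanoic acid
Product: 32 (2R)-N-[(2S,3S,4R,6E)-11-[(1S,2S)-2-butylcyclopropyl]-1,3,4-trihydroxyundec-6-en-2-yl]-2-hydroxypentacosanamide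
Conditions: EDC (free base), HOBt, THF/CH2Cl2, 40 °C
Reagents that add atoms: none
Why: Carbodiimide/HOBt amide coupling is chemoselective for the primary amine over the four hydroxyl groups, and the HOBt ester suppresses epimerisation of the α-hydroxy acid.

**Compound list**
1 | methyl (2E)-4-chlorobut-2-enoate | COC(=O)/C=C/CCl | starting material
2 | n-butylmagnesium bromide | CCCC[Mg]Br | starting material
3 | bromomagnesium enolate of methyl (3R)-3-(chloromethyl)heptanoate | CCCC[C@@H](CCl)C=C(OC)O[Mg]Br | intermediate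
4 | methyl (1S,2S)-2-butylcyclopropane-1-carboxylate | COC(=O)[C@H]1C[C@@H]1CCCC | intermediate
5 | [(1S,2S)-2-butylcyclopropyl]methanol | OC[C@H]1C[C@@H]1CCCC | intermediate
6 | (1S,2S)-2-butylcyclopropane-1-carbaldehyde | O=C[C@H]1C[C@@H]1CCCC | intermediate
7 | 2-(3-chloropropyl)-1,3-dioxolane | ClCCCC1OCCO1 | starting material
8 | [3-(1,3-dioxolan-2-yl)propyl]triphenylphosphonium iodide | [I-].c1ccccc1[P+](c1ccccc1)(c1ccccc1)CCCC1OCCO1 | intermediate
9 | [3-(1,3-dioxolan-2-yl)propylidene]triphenyl-λ5-phosphane (ylide) | c1ccccc1P(c1ccccc1)(c1ccccc1)=CCCC1OCCO1 | intermediate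
10 | 2-[(3Z)-4-[(1S,2S)-2-butylcyclopropyl]but-3-en-1-yl]-1,3-dioxolane | O1CCOC1CC/C=C\[C@H]2C[C@@H]2CCCC | intermediate
11 | 2-{4-[(1S,2S)-2-butylcyclopropyl]butyl}-1,3-dioxolane | O1CCOC1CCCC[C@H]2C[C@@H]2CCCC | intermediate
12 | 5-[(1S,2S)-2-butylcyclopropyl]pentanal | O=CCCCC[C@H]1C[C@@H]1CCCC | intermediate
13 | methyl N-(tert-butoxycarbonyl)-L-serinate | CC(C)(C)OC(=O)N[C@@H](CO)C(=O)OC | starting material
14 | 3-tert-butyl 4-methyl (4S)-2,2-dimethyl-1,3-oxazolidine-3,4-dicarboxylate | CC(C)(C)OC(=O)N1[C@@H](COC1(C)C)C(=O)OC | intermediate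
15 | tert-butyl (4S)-4-formyl-2,2-dimethyl-1,3-oxazolidine-3-carboxylate | CC(C)(C)OC(=O)N1[C@@H](COC1(C)C)C=O | intermediate
16 | [3-(benzyloxy)propyl]triphenylphosphonium bromide | [Br-].c1ccccc1[P+](c1ccccc1)(c1ccccc1)CCCOCc1ccccc1 | starting material
17 | [3-(benzyloxy)propylidene]triphenyl-λ5-phosphane (ylide) | c1ccccc1P(c1ccccc1)(c1ccccc1)=CCCOCc1ccccc1 | intermediate
18 | tert-butyl (4R)-4-[(1Z)-4-(benzyloxy)but-1-en-1-yl]-2,2-dimethyl-1,3-oxazolidine-3-carboxylate | CC(C)(C)OC(=O)N1[C@@H](COC1(C)C)/C=C\CCOCc2ccccc2 | intermediate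
19 | tert-butyl (4S)-4-[(1S,2R)-4-(benzyloxy)-1,2-dihydroxybutyl]-2,2-dimethyl-1,3-oxazolidine-3-carboxylate | CC(C)(C)OC(=O)N1[C@@H](COC1(C)C)[C@H](O)[C@H](O)CCOCc2ccccc2 | intermediate
20 | tert-butyl (4S)-4-[(4S,5R)-5-[2-(benzyloxy)ethyl]-2,2-dimethyl-1,3-dioxolan-4-yl]-2,2-dimethyl-1,3-oxazolidine-3-carboxylate | CC(C)(C)OC(=O)N1[C@@H](COC1(C)C)[C@@H]2OC(C)(C)O[C@@H]2CCOCc3ccccc3 | intermediate
21 | tert-butyl (4S)-4-[(4S,5R)-5-(2-hydroxyethyl)-2,2-dimethyl-1,3-dioxolan-4-yl]-2,2-dimethyl-1,3-oxazolidine-3-carboxylate | CC(C)(C)OC(=O)N1[C@@H](COC1(C)C)[C@@H]2OC(C)(C)O[C@@H]2CCO | intermediate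
22 | tert-butyl (4S)-4-[(4S,5R)-2,2-dimethyl-5-{2-[(1-phenyl-1H-tetrazol-5-yl)sulfanyl]ethyl}-1,3-dioxolan-4-yl]-2,2-dimethyl-1,3-oxazolidine-3-carboxylate | CC(C)(C)OC(=O)N1[C@@H](COC1(C)C)[C@@H]2OC(C)(C)O[C@@H]2CCSc3nnnn3-c4ccccc4 | intermediate
23 | tert-butyl (4S)-4-[(4S,5R)-2,2-dimethyl-5-{2-[(1-phenyl-1H-tetrazol-5-yl)sulfonyl]ethyl}-1,3-dioxolan-4-yl]-2,2-dimethyl-1,3-oxazolidine-3-carboxylate | CC(C)(C)OC(=O)N1[C@@H](COC1(C)C)[C@@H]2OC(C)(C)O[C@@H]2CCS(=O)(=O)c3nnnn3-c4ccccc4 | intermediate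
24 | 1-bromodocosane | CCCCCCCCCCCCCCCCCCCCCCBr | starting material
25 | methyl (2R)-oxirane-2-carboxylate | COC(=O)[C@H]1CO1 | starting material
26 | docosylmagnesium bromide | CCCCCCCCCCCCCCCCCCCCCC[Mg]Br | intermediate
27 | methyl (2R)-2-hydroxypentacosanoate | CCCCCCCCCCCCCCCCCCCCCCC[C@@H](O)C(=O)OC | intermediate
28 | (2R)-2-hydroxypentacosanoic acid | CCCCCCCCCCCCCCCCCCCCCCC[C@@H](O)C(=O)O | intermediate
29 | potassium α-sulfonyl carbanion of 23 | [K+].CC(C)(C)OC(=O)N1[C@@H](COC1(C)C)[C@@H]2OC(C)(C)O[C@@H]2C[CH-]S(=O)(=O)c3nnnn3-c4ccccc4 | intermediate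
30 | tert-butyl (4S)-4-[(4S,5R)-5-[(2E)-7-[(1S,2S)-2-butylcyclopropyl]hept-2-en-1-yl]-2,2-dimethyl-1,3-dioxolan-4-yl]-2,2-dimethyl-1,3-oxazolidine-3-carboxylate | CC(C)(C)OC(=O)N1[C@@H](COC1(C)C)[C@@H]2OC(C)(C)O[C@@H]2C/C=C/CCCC[C@H]3C[C@@H]3CCCC | intermediate
31 | (2S,3S,4R,6E)-2-amino-11-[(1S,2S)-2-butylcyclopropyl]undec-6-ene-1,3,4-triol | N[C@@H](CO)[C@H](O)[C@H](O)C/C=C/CCCC[C@H]1C[C@@H]1CCCC | intermediate
32 | (2R)-N-[(2S,3S,4R,6E)-11-[(1S,2S)-2-butylcyclopropyl]-1,3,4-trihydroxyundec-6-en-2-yl]-2-hydroxypentacosanamide | CCCCCCCCCCCCCCCCCCCCCCC[C@@H](O)C(=O)N[C@@H](CO)[C@H](O)[C@H](O)C/C=C/CCCC[C@H]1C[C@@H]1CCCC | target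

**Step count**
Total: 20 steps. Longest linear sequence: 11 steps (8, 9, 10, 11, 12, 13, 14, 15, 18, 19, 20 from 13), which is 55% of the total. The tail branch contributes 9 steps to the target, the phosphonium branch 7 and the acid branch 3.

**Three steps most likely to fail**

Step 1 (Michael/ring-closure cascade). The risks are competing SN2′ or 1,2-addition and an ee below what the two remote ring centres need. The fallback builds the ring by a directed carbenoid [2+1] addition instead. It does not set out from a numbered compound: it replaces 1 and 2 by commercial (2E)-hept-2-en-1-ol F1. Charette asymmetric Simmons–Smith cyclopropanation of F1 (Zn(CH2I)2·DME, (4R,5R)-2-butyl-N,N,N′,N′-tetramethyl-1,3,2-dioxaborolane-4,5-dicarboxamide, CH2Cl2, 0 °C → rt) delivers CH2 to the alkene face fixed by the zinc alkoxide–boronate complex, trans by stereospecific syn addition to the E-alkene. It gives 5 directly and comes back to the route there.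

Step 11 (dihydroxylation). Facial selectivity rests on substrate control alone and may be modest, with the diastereomers hard to separate. The fallback sets out from 15 and replaces steps 10–13 by a reagent-controlled C–C bond formation. Anti-selective α-hydroxyallylation of 15 with [(E)-3-(1,3,2-dioxaborinan-2-yl)allyl]diisopinocampheylborane (Ipc antipode matched with the Felkin preference of 15; Et2O, –78 °C; then NaOH/H2O2) gives tert-butyl (4S)-4-[(1S,2R)-1,2-dihydroxybut-3-en-1-yl]-2,2-dimethyl-1,3-oxazolidine-3-carboxylate F2. Acetonide formation (2,2-dimethoxypropane, PPTS) gives tert-butyl (4S)-4-[(4S,5R)-5-ethenyl-2,2-dimethyl-1,3-dioxolan-4-yl]-2,2-dimethyl-1,3-oxazolidine-3-carboxylate F3. Anti-Markovnikov hydroboration–oxidation of F3 (9-BBN, THF; NaOH/H2O2) gives 21, where it comes back to the route.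

Step 18 (Julia–Kocienski olefination). The risks are self-condensation of the metallated sulfone, aldol loss of 12 and erosion of E/Z. The fallback sets out from 21 and 12, replaces steps 14, 15 and 18, and forms C6=C7 by olefin cross-metathesis. Oxidation of 21 (Dess–Martin) gives tert-butyl (4S)-4-[(4S,5R)-2,2-dimethyl-5-(2-oxoethyl)-1,3-dioxolan-4-yl]-2,2-dimethyl-1,3-oxazolidine-3-carboxylate F4. Methylenation of F4 (Ph3P=CH2, THF, –78 °C → rt) gives tert-butyl (4S)-4-[(4S,5R)-2,2-dimethyl-5-(prop-2-en-1-yl)-1,3-dioxolan-4-yl]-2,2-dimethyl-1,3-oxazolidine-3-carboxylate F5. The same methylenation of 12 gives (1S,2S)-1-butyl-2-(hex-5-en-1-yl)cyclopropane F6. Cross-metathesis of F5 with excess F6 (Grubbs II, CH2Cl2, 40 °C; the Z isomer is removed on AgNO3-silica) gives 30, where it comes back to the route.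

**Further compounds**
F1 | step 1 | (2E)-hept-2-en-1-ol | CCCC/C=C/CO
F2 | step 11 | tert-butyl (4S)-4-[(1S,2R)-1,2-dihydroxybut-3-en-1-yl]-2,2-dimethyl-1,3-oxazolidine-3-carboxylate | CC(C)(C)OC(=O)N1[C@@H](COC1(C)C)[C@H](O)[C@H](O)C=C
F3 | step 11 | tert-butyl (4S)-4-[(4S,5R)-5-ethenyl-2,2-dimethyl-1,3-dioxolan-4-yl]-2,2-dimethyl-1,3-oxazolidine-3-carboxylate | CC(C)(C)OC(=O)N1[C@@H](COC1(C)C)[C@@H]2OC(C)(C)O[C@@H]2C=C
F4 | step 18 | tert-butyl (4S)-4-[(4S,5R)-2,2-dimethyl-5-(2-oxoethyl)-1,3-dioxolan-4-yl]-2,2-dimethyl-1,3-oxazolidine-3-carboxylate | CC(C)(C)OC(=O)N1[C@@H](COC1(C)C)[C@@H]2OC(C)(C)O[C@@H]2CC=O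
F5 | step 18 | tert-butyl (4S)-4-[(4S,5R)-2,2-dimethyl-5-(prop-2-en-1-yl)-1,3-dioxolan-4-yl]-2,2-dimethyl-1,3-oxazolidine-3-carboxylate | CC(C)(C)OC(=O)N1[C@@H](COC1(C)C)[C@@H]2OC(C)(C)O[C@@H]2CC=C
F6 | step 18 | (1S,2S)-1-butyl-2-(hex-5-en-1-yl)cyclopropane | C=CCCCC[C@H]1C[C@@H]1CCCC
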